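A closed flask keeps its charge: the substrate put in must stand as substrate, as target, or as something I do not read. The flask here is the larch run itself, followed further.

- larch: substrate 1.6 M; partner 1.5 equiv; temperature 25 °C; the very flask that is asked about, followed so far
- flask: substrate 1.6 M; partner 1.50 equiv; temperature 25 °C; time 3.0 min

- larch (time / min: target / %, substrate / %): 0.250: 11.3, 4.2; 0.417: 25.9, 0.8; 0.833: 45.5, 0.2; 1.50: 46.2, 0; 3.00: 40.1, 0.5

(scatter of a reading: 0.3 percentage points)

- target that was removed still counts
- the numbers in the tables scatter by 0.3 percentage points (one standard deviation)
- the earlier runs do not show what temperature does; that part of a forecast is a guess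

- Thursday's: change nothing and wait 6.0 min more
- Friday's: at 3.0 min raise the temperature by 20 K, then wait 6.0 min
- Monday's: at 3.0 min take out 90% of the target then present, then wait 6.0 min

* target, in percent of the substrate first charged, at 3.0 min
* the remedy with the largest gain of target, or "none" below 2 percentage points (Thursday's / Friday's / Monday's / none)
* target present, with what was taken out counted in, in percent of the substrate first charged, after Thursday's
* target present, with what was taken out counted in, in percent of the substrate first charged, after Friday's

I build it up. Substrate is the limiting reagent, with partner at 1.50 equiv. With the main step by itself, substrate + partner → target, target at 3.00 min would read 99.5%. It reads 40.1%, so 59.4% stands unread.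

Next comes an intermediate. Substrate reads 0.8% at 0.417 min, yet target still climbs to 45.5% at 0.833 min, so something stands between them.

Then comes a drain. Target falls from 46.2% at 1.50 min to 40.1% at 3.00 min. That gives 0.0944 /min, my apparent loss constant, the fall of ln c_target per minute between these two readings. If the drain runs one way, Thursday's leaves 22.8%.

Last comes a possible way back. Drained material may return, and the net fall then slows as it collects. Two readings give one constant, not a plateau, so I commit to a range: target now about 40.1%, and after Thursday's between 22.8% and that reading. I expect Thursday's to gain nothing. A way back would let Monday's removal draw material back to target, so I expect a gain there. Friday's I cannot size.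

The forecast says 40.1% now, 24.5% after Thursday's, 9% after Friday's, and best: none. It finds “no firm sign of reversibility”. Its Thursday's figure lies inside my range, but we part on Monday's.

The flask gives 40.2% now, 39.3% after Thursday's and 68.6% after Friday's. Best is Friday's, with a gain of 28 percentage points, and Monday's gains 19 points.

    substrate + partner → intermediate A (k = 0.180 /M/s, Ea = 50.0 kJ/mol)
    intermediate A → decomposed reagent (k = 0.0120 /s, Ea = 92.0 kJ/mol)
    intermediate A ⇌ intermediate B (K = 3.20, k = 0.170 /s, Ea = 86.0 kJ/mol, ΔH = −9.00 kJ/mol)
    intermediate C → target (k = 0.210 /s, Ea = 83.0 kJ/mol)
    target ⇌ isomer of the product (K = 1.20, k = 0.0180 /s, Ea = 85.0 kJ/mol, ΔH = −60.0 kJ/mol)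
    intermediate B ⇌ intermediate C (K = 14.0, k = 0.0450 /s, Ea = 86.0 kJ/mol, ΔH = −12.0 kJ/mol)
    (constants at 25 °C)

Over Thursday's, target falls at 0.003471 /min, far slower than 0.0944 /min, so the drain I read is not one-way. Target in this flask stands at 40.2% at 3.00 min mainly because of the loss of target to isomer of the product, both ways: the run with that step taken away holds 86.3%. If I read 0.0944 /min as a one-way drain and let it quicken with heat, I expect the repeat at 50 °C to hold less target than the 40.2% of this flask. That repeat instead holds more target than this flask: 69.1% at 3.00 min, against 12.8% of isomer of the product.

All runs come from a simulation with made-up constants, and the scatter is random.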